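## Retrosynthetic overview

1. The target comes from its 7-deoxo 15-alcohol by one chromium oxidation (allylic C7 CH2 to enone, C15 alcohol to aldehyde) and a Pinnick oxidation.
2. The side chain is built at C12–C13 by a B-alkyl Suzuki coupling of a C11=C12 vinyl group with (Z)-3-iodobut-2-en-1-ol; C13 is set by BINAP–Ru hydrogenation.
3. Ring B (bonds C7–C8 and C9–C10; stereocentres C8, C9, C10) comes from an exo Diels–Alder reaction of tiglic aldehyde with a ring A 1-vinylcyclohexene (proposed new catalytic asymmetric step).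
4. The ring A diene with quaternary C4 comes from a Still–Wittig [2,3] shift of a CBS-derived (S)-2-vinylcyclohexenol made from 3-methylcyclohex-2-enone.
5. Ring order: ring A is bought as a carbocycle, ring B is closed by the cycloaddition; the acetate of the target is the only protecting group.

Convention: decalins carry halimane numbering (ring A = C1–C5, C10; ring B = C5–C10; C4 bears CH3-19 and CH2-18; C8 bears CH3-17; C9 bears CH3-20 and the chain C11–C15 with CH3-16 on C13). 9-BBN = 9-borabicyclo[3.3.1]nonane; dppf = 1,1′-bis(diphenylphosphino)ferrocene; BINAP = 2,2′-bis(diphenylphosphino)-1,1′-binaphthyl.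

Assumption: the (R)-prolinol-derived oxazaborolidinium cation of step 7 is taken to expose the C2-Si face of the boron-bound s-trans enal (usual aryl-stacking model); if the opposite sense is found, its (S)-enantiomer is used and nothing else changes.

## Route

Step 1
Reactants: 1 3-methylcyclohex-2-en-1-one
Product: 2 2-iodo-3-methylcyclohex-2-en-1-one
Conditions: I2, K2CO3, 4-(dimethylamino)pyridine (20 mol %), THF/H2O 1:1, rt
Reagents that add atoms: iodine, II
Why: α-Iodination of the enone by conjugate addition of the amine, iodination of the enolate and elimination (Baylis–Hillman-type addition–elimination, Johnson iodination); no stereocentre is formed.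

Step 2
Reactants: 2 2-iodo-3-methylcyclohex-2-en-1-one
Product: 3 (1S)-2-iodo-3-methylcyclohex-2-en-1-ol
Conditions: (R)-1-methyl-3,3-diphenyltetrahydro-1H,3H-pyrrolo[1,2-c][1,3,2]oxazaborole [(R)-Me-CBS, 20 mol %], BH3·SMe2, THF, −20 °C; aqueous work-up
Reagents that add atoms: none
Why: Corey–Bakshi–Shibata reduction in which the iodo-alkene carbon is the large and the ring CH2 the small ketone substituent, so the (R)-catalyst gives the (S)-carbinol (about 95% ee expected), the stereocentre later relayed to C4.

Step 3
Reactants: 3 (1S)-2-iodo-3-methylcyclohex-2-en-1-ol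
Product: 4 (1S)-2-ethenyl-3-methylcyclohex-2-en-1-ol
Conditions: tributyl(vinyl)stannane, Pd(PPh3)4 (5 mol %), CuI (10 mol %), DMF, 50 °C
Reagents that add atoms: tributyl(vinyl)stannane, C=C[Sn](CCCC)(CCCC)CCCC
Why: Stille cross-coupling at the vinyl iodide (oxidative addition, copper-assisted transmetalation, reductive elimination); the free allylic alcohol is tolerated and its stereocentre is not involved.

Step 4
Reactants: 4 (1S)-2-ethenyl-3-methylcyclohex-2-en-1-ol
Product: 5 tributyl({[(1S)-2-ethenyl-3-methylcyclohex-2-en-1-yl]oxy}methyl)stannane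
Conditions: KH, THF, 0 °C; then Bu3SnCH2I, rt
Reagents that add atoms: tributyl(iodomethyl)stannane, CCCC[Sn](CCCC)(CCCC)CI
Why: Williamson ether synthesis (SN2 of the potassium alkoxide on the primary iodide); the carbinol configuration is retained because the C–O bond is not broken.

Step 5
Reactants: 5 tributyl({[(1S)-2-ethenyl-3-methylcyclohex-2-en-1-yl]oxy}methyl)stannane
Product: 7 [(1R)-2-ethenyl-1-methylcyclohex-2-en-1-yl]methanol, via α-lithiomethyl ether 6 (not isolated)
Conditions: n-BuLi, THF, −78 → −40 °C; H2O
Reagents that add atoms: none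
Why: Tin–lithium exchange gives the α-alkoxymethyllithium, which undergoes the suprafacial [2,3]-sigmatropic Still–Wittig rearrangement, so the CH2O carbon is delivered to the methyl-bearing alkene carbon on the face of the former C–O bond; this turns the (S)-carbinol into the (R)-quaternary centre C4 and moves the double bond to give the 1-vinylcyclohexene diene.

Step 6
Reactants: 7 [(1R)-2-ethenyl-1-methylcyclohex-2-en-1-yl]methanol
Product: 8 [(1R)-2-ethenyl-1-methylcyclohex-2-en-1-yl]methyl acetate
Conditions: Ac2O, pyridine, 4-(dimethylamino)pyridine (5 mol %), CH2Cl2, rt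
Reagents that add atoms: acetic anhydride, CC(=O)OC(C)=O
Why: Nucleophile-catalysed acylation of the primary neopentyl alcohol; it installs the acetate of the target, which is carried unchanged to the end.

Step 7
Reactants: 8 [(1R)-2-ethenyl-1-methylcyclohex-2-en-1-yl]methyl acetate; 9 (2E)-2-methylbut-2-enal (tiglic aldehyde)
Product: 10 [(1R,4aR,5R,6S)-5-formyl-1,5,6-trimethyl-1,2,3,4,4a,5,6,7-octahydronaphthalen-1-yl]methyl acetate
Conditions: (R)-1-(2-methylphenyl)-3,3-diphenyltetrahydro-1H,3H-pyrrolo[1,2-c][1,3,2]oxazaborole (20 mol %), HN(SO2CF3)2 (18 mol %), 9 (3 equiv), CH2Cl2, −78 → −40 °C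
Reagents that add atoms: none
Why: Proposed new method: a catalyst-controlled, exo-selective Diels–Alder reaction of an α,β-disubstituted enal with a 1-vinylcyclohexene carrying a quaternary allylic stereocentre, promoted by an N-protonated chiral oxazaborolidine; the aldehyde binds the cationic boron (formyl C–H···O contact) and its s-trans C=C stacks on a catalyst aryl group so that only the C2-Si face is open; the asynchronous transition state forms C7–C8 first (enal β-carbon to the unsubstituted diene terminus, the "ortho" orientation with respect to ring carbon C10) and the C9–C10 bond to the new quaternary centre second; the boron-bound formyl group stays exo because the endo region is occupied by the tert-alkyl substituent (C4) on the internal diene carbon, so the two methyl groups of the (E)-enal are endo and end up cis to each other and to C1 (H-10 trans to CH3-20); the enal approaches the diene face anti to CH2OAc, which is the pairing the catalyst also demands (matched case), so C8, C9 and C10 are set in one step relative to C4; the closest known reaction type is the chiral oxazaborolidinium-catalysed Diels–Alder reaction of 2-substituted acroleins with simple dienes, not shown for a trisubstituted enal and a stereogenic semicyclic diene forming a quaternary–tertiary C–C bond.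

Step 8
Reactants: 10 [(1R,4aR,5R,6S)-5-formyl-1,5,6-trimethyl-1,2,3,4,4a,5,6,7-octahydronaphthalen-1-yl]methyl acetate
Product: 11 [(1R,4aS,5R,6S)-5-ethenyl-1,5,6-trimethyl-1,2,3,4,4a,5,6,7-octahydronaphthalen-1-yl]methyl acetate
Conditions: Ph3PCH3Br, KN(SiMe3)2, THF, 0 °C → rt
Reagents that add atoms: methyltriphenylphosphonium bromide, C[P+](c1ccccc1)(c1ccccc1)c1ccccc1.[Br-]
Why: Wittig methylenation of the non-enolisable neopentyl aldehyde; the small salt-free ylide adds to the aldehyde much faster than to the acetate at 0 °C, and no stereocentre is touched.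

Step 9
Reactants: 12 but-2-yn-1-ol
Product: 14 (2Z)-3-iodobut-2-en-1-ol, via cyclic alkenylaluminate 13 (not isolated)
Conditions: NaAlH2(OCH2CH2OMe)2, THF, 0 °C → rt; EtOAc; then I2, −78 °C → rt
Reagents that add atoms: iodine, II
Why: Hydroxyl-directed trans-hydroalumination of the propargylic alcohol places aluminium on C3 cis to the CH2O group in a five-membered aluminate, and iodinolysis of the C–Al bond with retention gives the (Z)-iodoalkene.

Step 10
Reactants: 11 [(1R,4aS,5R,6S)-5-ethenyl-1,5,6-trimethyl-1,2,3,4,4a,5,6,7-octahydronaphthalen-1-yl]methyl acetate; 14 (2Z)-3-iodobut-2-en-1-ol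
Product: 16 (4R,8S,9R,10S,13Z)-18-acetoxyhalima-5,13-dien-15-ol, via B-alkyl-9-BBN borane 15 (not isolated)
Conditions: 9-BBN, THF, rt; then H2O, 14, PdCl2(dppf) (5 mol %), AsPh3 (5 mol %), K3PO4 (3 M aq.), DMF, rt
Reagents that add atoms: none
Why: 9-BBN hydroborates only the monosubstituted vinyl group (anti-Markovnikov; the hindered trisubstituted ring alkene is inert), and the B-alkyl Suzuki–Miyaura coupling forms C12–C13 with retention of the (Z)-iodoalkene geometry.

Step 11
Reactants: 16 (4R,8S,9R,10S,13Z)-18-acetoxyhalima-5,13-dien-15-ol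
Product: 17 (4R,8S,9R,10S,13R)-18-acetoxyhalim-5-en-15-ol
Conditions: Ru(OAc)2[(R)-BINAP] (1 mol %), H2 (100 atm), MeOH, rt
Reagents that add atoms: none
Why: Noyori hydroxyl-directed asymmetric hydrogenation of an allylic alcohol; as with nerol, the (Z)-allylic alcohol and the (R)-BINAP complex give the (R)-configured β-methyl alcohol (C13) under catalyst control, and the isolated, hindered C5=C6 bond is not reduced.

Step 12
Reactants: 17 (4R,8S,9R,10S,13R)-18-acetoxyhalim-5-en-15-ol
Product: 19 (4R,8R,9S,10S,13R)-18-acetoxy-7-oxohalim-5-en-15-al, via 7-deoxo aldehyde 18 (not isolated)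
Conditions: CrO3, 3,5-dimethylpyrazole (15 equiv each), CH2Cl2, −20 °C
Reagents that add atoms: chromium trioxide, O=[Cr](=O)=O
Why: The CrO3–3,5-dimethylpyrazole complex first oxidises the primary alcohol to the aldehyde (Corey–Fleet oxidation) and then the allylic C7 methylene to the enone (the standard allylic oxidation of 5-enes to 5-en-7-ones); C7 is the only allylic CH2, the tertiary allylic C10–H is shielded by quaternary C9, and C8 keeps the configuration set in step 7.

Step 13
Reactants: 19 (4R,8R,9S,10S,13R)-18-acetoxy-7-oxohalim-5-en-15-al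
Product: 20 (4R,8R,9S,10S,13R)-18-acetoxy-7-oxohalim-5-en-15-oic acid
Conditions: NaClO2, NaH2PO4, 2-methylbut-2-ene, t-BuOH/H2O, rt
Reagents that add atoms: sodium chlorite, [Na+].[O-]Cl=O
Why: Pinnick oxidation of the aldehyde by chlorous acid under buffered conditions (hypochlorous acid scavenged by the alkene); the enone, the acetate and the epimerisable C8 centre are untouched.

## Compound list

1 | 3-methylcyclohex-2-en-1-one | CC1=CC(=O)CCC1 | starting material
2 | 2-iodo-3-methylcyclohex-2-en-1-one | CC1=C(I)C(=O)CCC1 | intermediate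
3 | (1S)-2-iodo-3-methylcyclohex-2-en-1-ol | O[C@H]1CCCC(C)=C1I | intermediate
4 | (1S)-2-ethenyl-3-methylcyclohex-2-en-1-ol | O[C@H]1CCCC(C)=C1C=C | intermediate
5 | tributyl({[(1S)-2-ethenyl-3-methylcyclohex-2-en-1-yl]oxy}methyl)stannane | CCCC[Sn](CCCC)(CCCC)CO[C@H]1CCCC(C)=C1C=C | intermediate
6 | {[(1S)-2-ethenyl-3-methylcyclohex-2-en-1-yl]oxy}methyllithium | [Li]CO[C@H]1CCCC(C)=C1C=C | intermediate
7 | [(1R)-2-ethenyl-1-methylcyclohex-2-en-1-yl]methanol | OC[C@]1(C)CCCC=C1C=C | intermediate
8 | [(1R)-2-ethenyl-1-methylcyclohex-2-en-1-yl]methyl acetate | CC(=O)OC[C@]1(C)CCCC=C1C=C | intermediate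
9 | (2E)-2-methylbut-2-enal (tiglic aldehyde) | C/C=C(\C)C=O | starting material
10 | [(1R,4aR,5R,6S)-5-formyl-1,5,6-trimethyl-1,2,3,4,4a,5,6,7-octahydronaphthalen-1-yl]methyl acetate (halimane numbering 4R,8S,9R,10R; C11 aldehyde) | CC(=O)OC[C@]1(C)CCC[C@@H]2C1=CC[C@H](C)[C@@]2(C)C=O | intermediate
11 | [(1R,4aS,5R,6S)-5-ethenyl-1,5,6-trimethyl-1,2,3,4,4a,5,6,7-octahydronaphthalen-1-yl]methyl acetate (halimane numbering 4R,8S,9R,10S; C11=C12 vinyl) | CC(=O)OC[C@]1(C)CCC[C@@H]2C1=CC[C@H](C)[C@@]2(C)C=C | intermediate
12 | but-2-yn-1-ol | CC#CCO | starting material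
13 | sodium cyclic alkenylaluminate (five-membered 1,2-oxaluminole, Al on C3 of the butenyl unit, two 2-methoxyethoxy groups on Al) | CC1=CCO[Al-]1(OCCOC)OCCOC.[Na+] | intermediate
14 | (2Z)-3-iodobut-2-en-1-ol | C/C(I)=C/CO | intermediate
15 | 9-[(4R,8S,9R,10S)-18-acetoxy-13,14,15,16-tetranorhalim-5-en-12-yl]-9-borabicyclo[3.3.1]nonane | CC(=O)OC[C@]1(C)CCC[C@@H]2C1=CC[C@H](C)[C@@]2(C)CCB3C4CCCC3CCC4 | intermediate
16 | (4R,8S,9R,10S,13Z)-18-acetoxyhalima-5,13-dien-15-ol | CC(=O)OC[C@]1(C)CCC[C@@H]2C1=CC[C@H](C)[C@@]2(C)CC/C(C)=C\CO | intermediate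
17 | (4R,8S,9R,10S,13R)-18-acetoxyhalim-5-en-15-ol | CC(=O)OC[C@]1(C)CCC[C@@H]2C1=CC[C@H](C)[C@@]2(C)CC[C@@H](C)CCO | intermediate
18 | (4R,8S,9R,10S,13R)-18-acetoxyhalim-5-en-15-al | CC(=O)OC[C@]1(C)CCC[C@@H]2C1=CC[C@H](C)[C@@]2(C)CC[C@@H](C)CC=O | intermediate
19 | (4R,8R,9S,10S,13R)-18-acetoxy-7-oxohalim-5-en-15-al | CC(=O)OC[C@]1(C)CCC[C@@H]2C1=CC(=O)[C@H](C)[C@@]2(C)CC[C@@H](C)CC=O | intermediate
20 | (4R,8R,9S,10S,13R)-18-acetoxy-7-oxohalim-5-en-15-oic acid (CNP0210381.1) | CC(=O)OC[C@]1(C)CCC[C@@H]2C1=CC(=O)[C@H](C)[C@@]2(C)CC[C@@H](C)CC(=O)O | target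

## Step count and risks

Total step count: 13. Longest linear sequence: 12 steps (1 to 20 through steps 1–8 and 10–13); step 9 is a one-step side branch.

Steps most likely to fail:

Step 7 (proposed new cycloaddition). The risks are low reactivity of the trisubstituted enal, the regiochemistry, and exo/endo control.

Step 5 (Still–Wittig shift onto a tetrasubstituted diene carbon). The risk is a competing [1,2]-shift or a slow [2,3]-shift. The fallback sets out from 4 and returns at 7. Compound 4 is heated with N,N-dimethylformamide dimethyl acetal in xylene at 140 °C. This is the Büchi [2,3]-sigmatropic rearrangement of the alkoxy(dimethylamino)carbene, suprafacial like the main step, and it gives (1R)-2-ethenyl-N,N,1-trimethylcyclohex-2-ene-1-carboxamide F1. LiBHEt3 (THF, 0 °C → rt) reduces F1 to 7.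

Step 12 (allylic oxidation). The risks are attack at the tertiary allylic C10–H and incomplete conversion. The fallback sets out from 17 and returns at 19. 3-Chloroperoxybenzoic acid (NaHCO3, CH2Cl2, 0 °C) epoxidises the C5=C6 bond to give 18-acetoxy-5,6-epoxyhaliman-15-ol F2. PhSeNa (from PhSeSePh and NaBH4, EtOH, rt) opens the epoxide at the secondary carbon C6 to give 18-acetoxy-6-(phenylselanyl)halimane-5,15-diol F3. H2O2 (THF, 0 °C → rt) oxidises the selenide, and syn-elimination towards C7 gives the tertiary allylic alcohol 18-acetoxyhalim-6-ene-5,15-diol F4. [C5H5NH][CrO3Cl] (excess, CH2Cl2, rt) then oxidises the primary alcohol and converts the tertiary allylic alcohol into the transposed enone (Babler–Dauben oxidative 1,3-transposition), giving 19. The C5/C6 configuration of F2–F4 is erased in the last operation and is left open in their SMILES; all other centres are as in 17.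

Further compounds

F1 | step 5 | (1R)-2-ethenyl-N,N,1-trimethylcyclohex-2-ene-1-carboxamide | CN(C)C(=O)[C@]1(C)CCCC=C1C=C
F2 | step 12 | 18-acetoxy-5,6-epoxyhaliman-15-ol (other centres as in 17) | CC(=O)OC[C@]1(C)CCC[C@@H]2C13OC3C[C@H](C)[C@@]2(C)CC[C@@H](C)CCO
F3 | step 12 | 18-acetoxy-6-(phenylselanyl)halimane-5,15-diol (other centres as in 17) | CC(=O)OC[C@]1(C)CCC[C@@H]2C1(O)C([Se]c3ccccc3)C[C@H](C)[C@@]2(C)CC[C@@H](C)CCO
F4 | step 12 | 18-acetoxyhalim-6-ene-5,15-diol (other centres as in 17) | CC(=O)OC[C@]1(C)CCC[C@@H]2C1(O)C=C[C@H](C)[C@@]2(C)CC[C@@H](C)CCO
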